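(The data were generated by integration for an exercise, noise included.)

At the time of reading I wanted the top of G in the blue flask.

| flask | L | Z | remark | time |
|---|---|---|---|---|
| blue | 0.050 M | 1.5 equiv | the very flask that is asked about, followed so far |  |
| ochre | 0.025 M | 1.5 equiv | run made earlier |  |
| flask | 0.050 M | 1.50 equiv |  | 12 h |

| blue: time / h | blue: G / % | ochre: time / h | ochre: G / % |
|---|---|---|---|
| 0.0833 | 12.7 | 0.0833 | 6.8 |
| 0.250 | 18.9 | 0.333 | 14.2 |
| 0.833 | 12.8 | 1.33 | 8.4 |
| 2.50 | 1.9 | 5.00 | 0.5 |

(standard deviation of a reading: 0.5 percentage points)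

- the best time, 12 h at the latest, for G
- the amount of G, in percent of the L charged, at that time

In the blue run G read 12.7% at 0.0833 h and 12.8% at 0.833 h, equal within the scatter, so I put the top at the geometric mean of those times, 0.263 h, beside the highest reading, 18.9%. I carried one quantity, the surplus: Z charged minus L charged, in fractions of the L charge, here 0.500. If each L takes one Z, L goes first and Z keeps 33.3% of its own charge. G had already fallen to 1.9% by 2.50 h, so I expected no later rise.

The forecast gave 0.29 h (0.2 h to 0.4 h) and 19.3% (18.6% to 20.5%), and said: “After that, G only declines, so waiting until 12 h gains nothing.” The flask gave 19.2% at 0.301 h.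

    G → J (k = 2.60 × 10⁻⁵ /s)
    L + Z → E (k = 3.90 × 10⁻⁴ /M/s)
    G ⇌ D (K = 9.50, k = 1.00 × 10⁻⁴ /s)
    L + Z ⇌ G (K = 17.0 /M, k = 0.00860 /M/s)
    L + Z → Q (k = 0.0130 /M/s)

At 12.0 h this flask held L at 0.15% and Z at 33%, each of its own charge, so Z stood at the share reckoned from the surplus, with L the limiting reagent. The neighbour charged with 0.380 equiv of Z had a surplus of −0.620, so the same reckoning put Z first to go and left L 62.0% of its charge. At 12.0 h that neighbour's Z was down to 0.12% of its own charge, its best G had been 6.77%, and its L stood at 62%.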